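**Assumption:** the target has no stereocentre and is achiral, so there is no enantiomer to select. Intermediates 6 and 8–12 carry transient sp3 centres, are used as racemates or diastereomer mixtures, and all of these centres are lost on aromatisation.

## Retrosynthetic overview
- Target 17 comes from tosylate 16 by S–O hydrolysis. The OMe and both Br atoms of ring A come from OH-directed dibromination and methylation of 2-aryloxyphenol 14.
- Ring A of 14 is not coupled on. It is built on the ether oxygen by dehydrogenating 6-aryloxycyclohex-2-enone 12, so no Cu or Pd coupling is run next to C–Br bonds.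
- 12 comes from ring closure (intramolecular aldol) and decarboxylation of keto-aldehyde 8. The key C–C bond of 8 is made by intermolecular Michael addition of α-aryloxy-β-keto ester 6 to acrolein 7.
- 6 comes from SN2 of phenol 3 on chloride 5. Ring B is bought as catechol, and its Br pattern is set by the free OH while the other oxygen is masked as a tosylate.
- Ring order: ring B is commercial, and ring A is formed last by Michael addition, aldol closure and aromatisation.

## Route

**Step 1**
Reactants: 1 catechol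
Product: 2 2-hydroxyphenyl 4-methylbenzenesulfonate
Conditions: TsCl (1.0 equiv), catechol (1.5 equiv), Et3N (1.1 equiv), CH2Cl2, 0 °C to rt
Reagents that add atoms: tosyl chloride, Cc1ccc(cc1)S(=O)(=O)Cl
Why: O-sulfonylation with excess diol favours the monoester, because the first tosylate lowers the nucleophilicity of the neighbouring OH.

**Step 2**
Reactants: 2 2-hydroxyphenyl 4-methylbenzenesulfonate
Product: 3 3,5-dibromo-2-hydroxyphenyl 4-methylbenzenesulfonate
Conditions: Br2 (2.1 equiv), AcOH, rt
Reagents that add atoms: bromine, BrBr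
Why: In this electrophilic aromatic bromination the free OH is the only strong donor (the sulfonate oxygen is a poor one), so both Br atoms enter ortho and para to OH.

**Step 3**
Reactants: 4 tert-butyl acetoacetate
Product: 5 tert-butyl 2-chloro-3-oxobutanoate (racemic)
Conditions: SO2Cl2 (1.0 equiv), CH2Cl2, 0 °C, N2 sweep
Reagents that add atoms: sulfuryl chloride, ClS(Cl)(=O)=O
Why: α-Chlorination of the enol of a β-keto ester stops at the monochloride at 0 °C with one equivalent of reagent.

**Step 4**
Reactants: 3 3,5-dibromo-2-hydroxyphenyl 4-methylbenzenesulfonate; 5 tert-butyl 2-chloro-3-oxobutanoate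
Product: 6 tert-butyl 2-[2,4-dibromo-6-(tosyloxy)phenoxy]-3-oxobutanoate (racemic)
Conditions: K2CO3 (1.1 equiv), DMF, 50 °C
Reagents that add atoms: none
Why: This is a Williamson-type SN2 at a doubly activated α-chloro carbon, and phenol 3 (pKa about 7) is more acidic than 5, so the phenoxide meets neutral chloride. Intramolecular tosyl migration needs a non-linear five-membered transition state at sulfur and is disfavoured.

**Step 5 (key C–C bond)**
Reactants: 6 tert-butyl 2-[2,4-dibromo-6-(tosyloxy)phenoxy]-3-oxobutanoate; 7 acrolein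
Product: 8 tert-butyl 2-acetyl-2-[2,4-dibromo-6-(tosyloxy)phenoxy]-5-oxopentanoate (racemic)
Conditions: acrolein (1.5 equiv), Et3N (0.1 equiv), BHT (trace), MeCN, 0 °C to rt
Reagents that add atoms: none
Why: Intermolecular Michael addition of a stabilised tertiary β-keto ester enolate to the unhindered terminus of acrolein gives a single adduct, because the donor has only one acidic H. The new quaternary centre is racemic and is erased later.

**Step 6**
Reactants: 8 tert-butyl 2-acetyl-2-[2,4-dibromo-6-(tosyloxy)phenoxy]-5-oxopentanoate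
Product: 10 tert-butyl 1-[2,4-dibromo-6-(tosyloxy)phenoxy]-2-oxocyclohex-3-ene-1-carboxylate (racemic), via aldol adduct 9 (not isolated)
Conditions: pyrrolidine (0.2 equiv), AcOH (0.2 equiv), 4 Å MS, toluene, rt to 50 °C
Reagents that add atoms: none
Why: In this intramolecular aldol condensation (the ring-closing half of a Robinson annulation) only attack of the acetyl CH3 on the aldehyde gives an unstrained ring. Every other enol/carbonyl pairing would close a four-membered ring.

**Step 7**
Reactants: 10 tert-butyl 1-[2,4-dibromo-6-(tosyloxy)phenoxy]-2-oxocyclohex-3-ene-1-carboxylate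
Product: 12 6-[2,4-dibromo-6-(tosyloxy)phenoxy]cyclohex-2-en-1-one (racemic), via keto acid 11 (not isolated)
Conditions: TFA/CH2Cl2 1:3, 0 °C to rt; concentrate; toluene, 60 °C
Reagents that add atoms: none
Why: Acidolysis of the tert-butyl ester followed by β-keto acid decarboxylation avoids hydroxide, which could cause retro-Claisen ring opening, and avoids hot strong acid, which could expel ArOH.

**Step 8**
Reactants: 12 6-[2,4-dibromo-6-(tosyloxy)phenoxy]cyclohex-2-en-1-one
Product: 14 3,5-dibromo-2-(2-hydroxyphenoxy)phenyl 4-methylbenzenesulfonate, via cross-conjugated dienone 13 (not isolated)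
Conditions: DDQ (1.2 equiv), 1,4-dioxane, 90 °C
Reagents that add atoms: none
Why: In this DDQ dehydrogenation hydride is taken from C5 of the aryloxy-substituted enol, and the resulting 2,5-dienone tautomerises irreversibly to the phenol. The ArBr and OTs groups are inert.

**Step 9**
Reactants: 14 3,5-dibromo-2-(2-hydroxyphenoxy)phenyl 4-methylbenzenesulfonate
Product: 15 3,5-dibromo-2-(3,5-dibromo-2-hydroxyphenoxy)phenyl 4-methylbenzenesulfonate
Conditions: Br2 (2.1 equiv), AcOH/CH2Cl2, 0 °C to rt
Reagents that add atoms: bromine, BrBr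
Why: Electrophilic bromination ortho and para to the free phenol takes place only on ring A, because ring B (two Br, OTs) and the tolyl ring are strongly deactivated.

**Step 10**
Reactants: 15 3,5-dibromo-2-(3,5-dibromo-2-hydroxyphenoxy)phenyl 4-methylbenzenesulfonate
Product: 16 3,5-dibromo-2-(3,5-dibromo-2-methoxyphenoxy)phenyl 4-methylbenzenesulfonate
Conditions: MeI (1.5 equiv), K2CO3 (1.5 equiv), DMF, rt
Reagents that add atoms: iodomethane, CI
Why: Williamson O-methylation of the only free phenol proceeds at rt, and neither ring is activated enough for a Smiles rearrangement under these conditions.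

**Step 11**
Reactants: 16 3,5-dibromo-2-(3,5-dibromo-2-methoxyphenoxy)phenyl 4-methylbenzenesulfonate
Product: 17 3,5-dibromo-2-(3,5-dibromo-2-methoxyphenoxy)phenol (target)
Conditions: 2 M aq NaOH (5 equiv), 1,4-dioxane, 80 °C; then 1 M HCl
Reagents that add atoms: none
Why: Hydroxide cleaves the S–O bond of the aryl sulfonate, helped by the electron-poor dibromophenoxide leaving group. Alcohol-free medium prevents formation of methyl tosylate, which could re-alkylate the phenoxide.

## Compound list
1 | catechol | Oc1ccccc1O | starting material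
2 | 2-hydroxyphenyl 4-methylbenzenesulfonate | Cc1ccc(cc1)S(=O)(=O)Oc1ccccc1O | intermediate
3 | 3,5-dibromo-2-hydroxyphenyl 4-methylbenzenesulfonate | Cc1ccc(cc1)S(=O)(=O)Oc1cc(Br)cc(Br)c1O | intermediate
4 | tert-butyl acetoacetate | CC(=O)CC(=O)OC(C)(C)C | starting material
5 | tert-butyl 2-chloro-3-oxobutanoate (racemic) | CC(=O)C(Cl)C(=O)OC(C)(C)C | intermediate
6 | tert-butyl 2-[2,4-dibromo-6-(tosyloxy)phenoxy]-3-oxobutanoate (racemic) | CC(=O)C(Oc1c(Br)cc(Br)cc1OS(=O)(=O)c1ccc(C)cc1)C(=O)OC(C)(C)C | intermediate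
7 | acrolein | C=CC=O | starting material
8 | tert-butyl 2-acetyl-2-[2,4-dibromo-6-(tosyloxy)phenoxy]-5-oxopentanoate (racemic) | CC(=O)C(CCC=O)(Oc1c(Br)cc(Br)cc1OS(=O)(=O)c1ccc(C)cc1)C(=O)OC(C)(C)C | intermediate
9 | tert-butyl 1-[2,4-dibromo-6-(tosyloxy)phenoxy]-4-hydroxy-2-oxocyclohexane-1-carboxylate (diastereomer mixture, not isolated) | O=C1CC(O)CCC1(Oc2c(Br)cc(Br)cc2OS(=O)(=O)c2ccc(C)cc2)C(=O)OC(C)(C)C | intermediate
10 | tert-butyl 1-[2,4-dibromo-6-(tosyloxy)phenoxy]-2-oxocyclohex-3-ene-1-carboxylate (racemic) | O=C1C=CCCC1(Oc2c(Br)cc(Br)cc2OS(=O)(=O)c2ccc(C)cc2)C(=O)OC(C)(C)C | intermediate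
11 | 1-[2,4-dibromo-6-(tosyloxy)phenoxy]-2-oxocyclohex-3-ene-1-carboxylic acid (not isolated) | O=C1C=CCCC1(Oc2c(Br)cc(Br)cc2OS(=O)(=O)c2ccc(C)cc2)C(=O)O | intermediate
12 | 6-[2,4-dibromo-6-(tosyloxy)phenoxy]cyclohex-2-en-1-one (racemic) | O=C1C=CCCC1Oc2c(Br)cc(Br)cc2OS(=O)(=O)c2ccc(C)cc2 | intermediate
13 | 2-[2,4-dibromo-6-(tosyloxy)phenoxy]cyclohexa-2,5-dien-1-one (not isolated) | O=C1C=CCC=C1Oc2c(Br)cc(Br)cc2OS(=O)(=O)c2ccc(C)cc2 | intermediate
14 | 3,5-dibromo-2-(2-hydroxyphenoxy)phenyl 4-methylbenzenesulfonate | Oc1ccccc1Oc1c(Br)cc(Br)cc1OS(=O)(=O)c1ccc(C)cc1 | intermediate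
15 | 3,5-dibromo-2-(3,5-dibromo-2-hydroxyphenoxy)phenyl 4-methylbenzenesulfonate | Oc1c(Br)cc(Br)cc1Oc1c(Br)cc(Br)cc1OS(=O)(=O)c1ccc(C)cc1 | intermediate
16 | 3,5-dibromo-2-(3,5-dibromo-2-methoxyphenoxy)phenyl 4-methylbenzenesulfonate | COc1c(Br)cc(Br)cc1Oc1c(Br)cc(Br)cc1OS(=O)(=O)c1ccc(C)cc1 | intermediate
17 | 3,5-dibromo-2-(3,5-dibromo-2-methoxyphenoxy)phenol | COc1c(Br)cc(Br)cc1Oc1c(O)cc(Br)cc1Br | target

## Step count
- Total steps: 11
- Longest linear sequence: 10 (steps 1, 2, 4–11)

## Three steps most likely to fail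

**Step 4.** A hindered, weakly nucleophilic phenoxide must displace a secondary, acidic chloride.

The fallback sets out from 3 and returns at 6, building the β-keto ester after the C–O bond instead of before it. Phenol 3 is alkylated with the primary halide tert-butyl bromoacetate (K2CO3, acetone, reflux). This gives tert-butyl 2-[2,4-dibromo-6-(tosyloxy)phenoxy]acetate F1. Its lithium enolate (LiHMDS 2.2 equiv, THF, −78 °C) is then C-acetylated with N-acetylimidazole in a crossed Claisen condensation, which delivers 6.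

**Step 6.** The methyl ketone sits beside a crowded quaternary carbon, so closure may be slow and the aldehyde may oligomerise.

The fallback sets out from 8 and returns at 12, removing the ester before ring closure.
- TFA/CH2Cl2 converts 8 into 2-acetyl-2-[2,4-dibromo-6-(tosyloxy)phenoxy]-5-oxopentanoic acid F2.
- F2 loses CO2 on warming to give 4-[2,4-dibromo-6-(tosyloxy)phenoxy]-5-oxohexanal F3.
- The now unhindered ketone of F3 closes under piperidinium acetate in toluene at 60 °C through 2-[2,4-dibromo-6-(tosyloxy)phenoxy]-5-hydroxycyclohexan-1-one F4.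
- F4 dehydrates to 12.

**Step 8.** The DDQ dehydrogenation may be incomplete, or ArOH may be lost to give plain phenol.

The fallback sets out from 12 and returns at 14 through 13, replacing hydride abstraction with a low-temperature syn elimination.
- Kinetic α'-deprotonation (LiHMDS, THF, −78 °C) and trapping with PhSeCl gives 6-[2,4-dibromo-6-(tosyloxy)phenoxy]-6-(phenylselanyl)cyclohex-2-en-1-one F5.
- H2O2/pyridine in CH2Cl2 at 0 °C forms the selenoxide F6.
- F6 eliminates towards C5 to give dienone 13, which tautomerises to 14.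

## Further compounds
F1 | step 4 | tert-butyl 2-[2,4-dibromo-6-(tosyloxy)phenoxy]acetate | CC(C)(C)OC(=O)COc1c(Br)cc(Br)cc1OS(=O)(=O)c1ccc(C)cc1
F2 | step 6 | 2-acetyl-2-[2,4-dibromo-6-(tosyloxy)phenoxy]-5-oxopentanoic acid | CC(=O)C(CCC=O)(Oc1c(Br)cc(Br)cc1OS(=O)(=O)c1ccc(C)cc1)C(=O)O
F3 | step 6 | 4-[2,4-dibromo-6-(tosyloxy)phenoxy]-5-oxohexanal | CC(=O)C(CCC=O)Oc1c(Br)cc(Br)cc1OS(=O)(=O)c1ccc(C)cc1
F4 | step 6 | 2-[2,4-dibromo-6-(tosyloxy)phenoxy]-5-hydroxycyclohexan-1-one | O=C1CC(O)CCC1Oc2c(Br)cc(Br)cc2OS(=O)(=O)c2ccc(C)cc2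
F5 | step 8 | 6-[2,4-dibromo-6-(tosyloxy)phenoxy]-6-(phenylselanyl)cyclohex-2-en-1-one | O=C1C=CCCC1([Se]c2ccccc2)Oc2c(Br)cc(Br)cc2OS(=O)(=O)c2ccc(C)cc2
F6 | step 8 | 6-[2,4-dibromo-6-(tosyloxy)phenoxy]-6-(phenylseleninyl)cyclohex-2-en-1-one | O=C1C=CCCC1([Se](=O)c2ccccc2)Oc2c(Br)cc(Br)cc2OS(=O)(=O)c2ccc(C)cc2
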